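## Retrosynthetic overview

1. The caffeate ester is cut last: Mitsunobu esterification of the primary C15–OH with unprotected caffeic acid, then removal of the C2 silyl ether.
2. Rings A and B form in one operation (A first, then B) by a polyene bicyclisation that copies the diterpene cyclase path: initiation at C4, C4–C5 then C10–C9 bond formation, loss of H-7. The substrate is an acyclic (E,E)-triene whose only carbinol centre (C2, as OTBS) sets C5, C9 and C10.
3. The triene is cut at C5–C6 (B-alkyl Suzuki–Miyaura) into an (E)-alkenyl iodide and a dienol made from (S)-citronellol, which supplies C13.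
4. The alkenyl iodide comes from (S)-epichlorohydrin, which supplies C2, by isopropenyl opening, acetylide extension and Negishi carboalumination–iodination.

Assumption: positions are given in labdane numbering (decalin C1–C10, side chain C11–C15, methyls C16 on C13, C17 on C8, C18/C19 on C4, C20 on C10); compounds 1, 2, 9 and 15 are bought.

## Route

Step 1
Reactants: 1 (S)-epichlorohydrin; 2 isopropenylmagnesium bromide
Product: 3 (2S)-1-chloro-4-methylpent-4-en-2-ol
Conditions: CuI (10 mol %), THF, −40 → −20 °C; aq. NH4Cl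
Reagents that add atoms: none
Why: Copper-catalysed Grignard opening of the epoxide at its unsubstituted CH2 leaves the carbinol carbon untouched, so the chiral-pool (S) centre becomes C2 of the target.

Step 2
Reactants: 3 (2S)-1-chloro-4-methylpent-4-en-2-ol
Product: 5 (4S)-2-methylhept-1-en-6-yn-4-ol, via (2S)-2-(2-methylallyl)oxirane 4 (not isolated)
Conditions: LiC≡CH·H2NCH2CH2NH2 (3 equiv), DMSO, 0 °C → rt; H2O
Reagents that add atoms: lithium acetylide ethylenediamine complex, [Li+].[C-]#C.NCCN
Why: The first equivalent of acetylide closes the chlorohydrin to the epoxide and the next opens it at the terminal carbon (acetylide epoxide opening, SN2), so the stereocentre is again not involved and stays (S).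

Step 3
Reactants: 5 (4S)-2-methylhept-1-en-6-yn-4-ol
Product: 6 (4S)-4-[(tert-butyldimethylsilyl)oxy]-2-methylhept-1-en-6-yne
Conditions: TBSCl, imidazole, DMF, rt
Reagents that add atoms: tert-butyldimethylsilyl chloride, CC(C)(C)[Si](C)(C)Cl
Why: Standard silyl ether formation; the bulky OTBS later acts as the equatorial anchor in the bicyclisation, cannot add to the C4 cation, and keeps the C2 oxygen distinct from the C15 alcohol.

Step 4
Reactants: 6 (4S)-4-[(tert-butyldimethylsilyl)oxy]-2-methylhept-1-en-6-yne
Product: 8 (1E,4S)-4-[(tert-butyldimethylsilyl)oxy]-1-iodo-2,6-dimethylhepta-1,6-diene, via alkenyldimethylalane 7 (not isolated)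
Conditions: Me3Al (2.5 equiv), Cp2ZrCl2 (0.25 equiv), CH2Cl2, 0 °C → rt; then I2, THF, −30 → 0 °C
Reagents that add atoms: trimethylaluminium, C[Al](C)C; iodine, II
Why: Negishi zirconium-catalysed carboalumination adds Me–Al syn across the terminal alkyne with methyl on the internal carbon, and iodinolysis with retention gives the (E)-iodide (the C5=C10 geometry), while the 1,1-disubstituted alkene is inert under these conditions.

Step 5
Reactants: 9 (S)-citronellol
Product: 10 (2E,6S)-8-hydroxy-2,6-dimethyloct-2-enal
Conditions: SeO2 (1.1 equiv), EtOH, reflux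
Reagents that add atoms: selenium dioxide, O=[Se]=O
Why: Riley allylic oxidation (ene reaction then [2,3]-sigmatropic shift) attacks only the methyl group trans to the chain and gives the (E)-enal, which fixes the C8=C9 geometry; the saturated primary alcohol and C13 are not affected.

Step 6
Reactants: 10 (2E,6S)-8-hydroxy-2,6-dimethyloct-2-enal
Product: 11 (3S,6E)-3,7-dimethylnona-6,8-dien-1-ol
Conditions: Ph3PCH3Br (1.5 equiv), KOtBu (1.4 equiv), THF, 0 °C → rt
Reagents that add atoms: methyltriphenylphosphonium bromide, C[P+](c1ccccc1)(c1ccccc1)c1ccccc1.[Br-]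
Why: Wittig methylenation of the enal carbonyl gives the 1,3-diene without touching the (E)-trisubstituted alkene, and the ylide is too weak a base to be consumed by the free alcohol.

Step 7
Reactants: 11 (3S,6E)-3,7-dimethylnona-6,8-dien-1-ol; 8 (1E,4S)-4-[(tert-butyldimethylsilyl)oxy]-1-iodo-2,6-dimethylhepta-1,6-diene
Product: 13 (3S,6E,10E,13S)-13-[(tert-butyldimethylsilyl)oxy]-3,7,11,15-tetramethylhexadeca-6,10,15-trien-1-ol, via B-alkyl-9-BBN borane 12 (not isolated)
Conditions: 9-BBN (2.2 equiv), THF, 0 °C → rt; then 8, Pd(dppf)Cl2 (5 mol %), AsPh3 (10 mol %), 3 M aq. K3PO4, DMF, rt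
Reagents that add atoms: none
Why: 9-BBN hydroborates only the monosubstituted vinyl group with boron at the terminal carbon (one further equivalent is held by the OH as a borinate that hydrolyses on work-up), and the B-alkyl Suzuki–Miyaura coupling joins C6 to C5 with retention of the (E)-iodide geometry.

Step 8
Reactants: 13 (3S,6E,10E,13S)-13-[(tert-butyldimethylsilyl)oxy]-3,7,11,15-tetramethylhexadeca-6,10,15-trien-1-ol
Product: 14 (2S,5S,9S,10S,13S)-2-[(tert-butyldimethylsilyl)oxy]labd-7-en-15-ol
Conditions: C36H52CoN2O2 [N,N'-bis(3,5-di-tert-butylsalicylidene)-1,2-cyclohexanediaminocobalt, divalent cobalt] (5 mol %), N-fluoro-2,4,6-trimethylpyridinium triflate (1.5 equiv), (Me2SiH)2O (1.5 equiv), (CF3)2CHOH, 0 °C → rt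
Reagents that add atoms: none
Why: Proposed new method: the cobalt hydride made from the cobalt salen complex, the N-fluoropyridinium oxidant and the silane gives H• only to the 1,1-disubstituted alkene (Markovnikov hydrogen-atom transfer), the tertiary C4 radical closes 6-endo on C5 and the C10 radical 6-endo on C9 through a chair–chair transition state with the C2 OTBS equatorial (the other fold puts it 1,3-diaxial to the C10 and axial C4 methyls), so the C2 centre sets 5S, 9S and 10S with the trans ring fusion and equatorial side chain coming from the two (E)-alkenes, and the C8 radical is oxidised (radical–polar crossover) and loses H-7 to collidine, any 8(17)-ene being taken up again by the cobalt hydride and moved to the trisubstituted 7-ene; the closest known reaction type is the cobalt-salen hydrogen-atom-transfer-initiated radical–polar crossover bicyclisation of polyenes that end on arenes, together with cobalt-hydride cycloisomerisation and one-position alkene isomerisation.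

Step 9
Reactants: 14 (2S,5S,9S,10S,13S)-2-[(tert-butyldimethylsilyl)oxy]labd-7-en-15-ol; 15 caffeic acid
Product: 16 (2S,5S,9S,10S,13S)-2-[(tert-butyldimethylsilyl)oxy]labd-7-en-15-yl (E)-caffeate
Conditions: PPh3 (1.3 equiv), DIAD (1.3 equiv), THF, 0 °C → rt
Reagents that add atoms: none
Why: Mitsunobu esterification, in which the alkoxyphosphonium ion of the unhindered primary alcohol is displaced by the carboxylate (pKa about 4.6, far more acidic than the catechol OH groups), so the ester forms without phenol protection and the (E)-enoate is untouched.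

Step 10
Reactants: 16 (2S,5S,9S,10S,13S)-2-[(tert-butyldimethylsilyl)oxy]labd-7-en-15-yl (E)-caffeate
Product: 17 (2S,5S,9S,10S,13S)-2-hydroxylabd-7-en-15-yl (E)-caffeate
Conditions: HF·pyridine, pyridine, THF, 0 °C → rt
Reagents that add atoms: none
Why: Fluoride-driven desilylation under buffered conditions cleaves the secondary TBS ether without affecting the cinnamate ester, the catechol or the trisubstituted alkene, and no stereocentre is involved.

## Compound list

1 | (S)-epichlorohydrin, (2S)-2-(chloromethyl)oxirane | ClC[C@@H]1CO1 | starting material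
2 | isopropenylmagnesium bromide, CH2=C(CH3)MgBr | CC(=C)[Mg]Br | starting material
3 | (2S)-1-chloro-4-methylpent-4-en-2-ol | CC(=C)C[C@H](O)CCl | intermediate
4 | (2S)-2-(2-methylprop-2-en-1-yl)oxirane, not isolated | CC(=C)C[C@H]1CO1 | intermediate
5 | (4S)-2-methylhept-1-en-6-yn-4-ol | CC(=C)C[C@H](O)CC#C | intermediate
6 | (4S)-4-[(tert-butyldimethylsilyl)oxy]-2-methylhept-1-en-6-yne | CC(=C)C[C@H](O[Si](C)(C)C(C)(C)C)CC#C | intermediate
7 | [(1E,4S)-4-[(tert-butyldimethylsilyl)oxy]-2,6-dimethylhepta-1,6-dien-1-yl]dimethylalane, not isolated | CC(=C)C[C@H](O[Si](C)(C)C(C)(C)C)C/C(C)=C/[Al](C)C | intermediate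
8 | (1E,4S)-4-[(tert-butyldimethylsilyl)oxy]-1-iodo-2,6-dimethylhepta-1,6-diene | CC(=C)C[C@H](O[Si](C)(C)C(C)(C)C)C/C(C)=C/I | intermediate
9 | (S)-citronellol, (3S)-3,7-dimethyloct-6-en-1-ol | CC(C)=CCC[C@H](C)CCO | starting material
10 | (2E,6S)-8-hydroxy-2,6-dimethyloct-2-enal | O=C/C(C)=C/CC[C@H](C)CCO | intermediate
11 | (3S,6E)-3,7-dimethylnona-6,8-dien-1-ol | C=C/C(C)=C/CC[C@H](C)CCO | intermediate
12 | (3S,6E)-9-(9-borabicyclo[3.3.1]nonan-9-yl)-3,7-dimethylnon-6-en-1-yl 9-borabicyclo[3.3.1]nonan-9-yl ether (C-boryl and O-boryl), not isolated | B1(CC/C(C)=C/CC[C@H](C)CCOB2C3CCCC2CCC3)C2CCCC1CCC2 | intermediate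
13 | (3S,6E,10E,13S)-13-[(tert-butyldimethylsilyl)oxy]-3,7,11,15-tetramethylhexadeca-6,10,15-trien-1-ol | CC(=C)C[C@H](O[Si](C)(C)C(C)(C)C)C/C(C)=C/CC/C(C)=C/CC[C@H](C)CCO | intermediate
14 | (2S,5S,9S,10S,13S)-2-[(tert-butyldimethylsilyl)oxy]labd-7-en-15-ol, i.e. (3S)-5-[(1S,4aS,7S,8aS)-7-(TBS-oxy)-2,5,5,8a-tetramethyl-1,4,4a,5,6,7,8,8a-octahydronaphthalen-1-yl]-3-methylpentan-1-ol | CC1=CC[C@H]2C(C)(C)C[C@H](O[Si](C)(C)C(C)(C)C)C[C@]2(C)[C@H]1CC[C@H](C)CCO | intermediate
15 | caffeic acid, (2E)-3-(3,4-dihydroxyphenyl)prop-2-enoic acid | O=C(O)/C=C/c1ccc(O)c(O)c1 | starting material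
16 | (2S,5S,9S,10S,13S)-2-[(tert-butyldimethylsilyl)oxy]labd-7-en-15-yl (2E)-3-(3,4-dihydroxyphenyl)prop-2-enoate | CC1=CC[C@H]2C(C)(C)C[C@H](O[Si](C)(C)C(C)(C)C)C[C@]2(C)[C@H]1CC[C@H](C)CCOC(=O)/C=C/c1ccc(O)c(O)c1 | intermediate
17 | CNP0206083.1, (3S)-5-[(1S,4aS,7S,8aS)-7-hydroxy-2,5,5,8a-tetramethyl-1,4,4a,5,6,7,8,8a-octahydronaphthalen-1-yl]-3-methylpentyl (2E)-3-(3,4-dihydroxyphenyl)prop-2-enoate | CC1=CC[C@H]2C(C)(C)C[C@H](O)C[C@]2(C)[C@H]1CC[C@H](C)CCOC(=O)/C=C/c1ccc(O)c(O)c1 | target

## Count and risks

Total steps: 10. Longest linear sequence: 8 (steps 1, 2, 3, 4, 7, 8, 9, 10); the citronellol branch (steps 5, 6) joins at step 7.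

Three steps most likely to fail:

Step 8 is the main risk. The hydrogen-atom-transfer bicyclisation has not been run with an alkene terminus or with a C2 silyloxy group as the only stereocontrol element. It may stall after ring A, trap the C8 cation with fluoride or solvent, or give 8(17)- and 8-ene isomers, which would need AgNO3-impregnated silica for removal. The fallback sets out from 13 and replaces the radical initiation by a two-electron electrophile. The Hg(OTf)2·N,N-dimethylaniline complex (divalent mercury, 1.2 equiv, MeNO2, −20 °C) attacks the same terminal alkene at its CH2 and triggers a cationic bicyclisation ended by proton loss. Aqueous NaCl then gives (2R,5R,9S,10R,13S)-2-[(tert-butyldimethylsilyl)oxy]-18-(chloromercurio)labd-7-en-15-ol F1 (either C4 epimer serves). NaBH4 in aqueous NaOH/THF at 0 °C exchanges mercury for hydrogen and the route is rejoined at 14.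

Step 9 is the second risk. The azodicarboxylate may oxidise the free catechol, or a phenol may be alkylated instead of the acid. The fallback sets out from 14 and builds the cinnamate on the alcohol. Heating 14 with Meldrum's acid in toluene at 100 °C gives the malonic acid half-ester 3-{[(2S,5S,9S,10S,13S)-2-[(tert-butyldimethylsilyl)oxy]labd-7-en-15-yl]oxy}-3-oxopropanoic acid F2. Knoevenagel–Doebner condensation of F2 with 3,4-dihydroxybenzaldehyde (pyridine, catalytic piperidine, 70 °C) loses CO2 and returns to the route at 16.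

Step 5 is the third risk. Selenium dioxide oxidation straight to the enal on an unprotected alcohol is usually low-yielding and can stop at the allylic alcohol or over-oxidise. The fallback sets out from 9 and builds the enal by olefination. Ozonolysis (O3, CH2Cl2/MeOH, −78 °C, then Me2S) gives (4S)-6-hydroxy-4-methylhexanal F3. Wittig reaction of F3 with the stabilised ylide Ph3P=C(CH3)CHO in toluene at 80 °C gives the (E)-enal and rejoins the route at 10.

## Further compounds

F1 | step 8 | (2R,5R,9S,10R,13S)-2-[(tert-butyldimethylsilyl)oxy]-18-(chloromercurio)labd-7-en-15-ol | CC1=CC[C@H]2[C@](C)(C[Hg]Cl)C[C@H](O[Si](C)(C)C(C)(C)C)C[C@]2(C)[C@H]1CC[C@H](C)CCO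
F2 | step 9 | 3-{[(2S,5S,9S,10S,13S)-2-[(tert-butyldimethylsilyl)oxy]labd-7-en-15-yl]oxy}-3-oxopropanoic acid | CC1=CC[C@H]2C(C)(C)C[C@H](O[Si](C)(C)C(C)(C)C)C[C@]2(C)[C@H]1CC[C@H](C)CCOC(=O)CC(=O)O
F3 | step 5 | (4S)-6-hydroxy-4-methylhexanal | O=CCC[C@H](C)CCO
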